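The C6 ketone sits beside the ring-fusion pair C5 (CH) and C4 (tertiary carbinol), so the C4–C5 bond can be read as the result of a 1,2-shift of C4 from C6 to C5. Locants: cycloheptanone C1 (CHMe), C2, C3, C4, C5, C6 (C=O), C7 (quaternary); cyclopentane C4, C5, C8, C9 (CHOH), C10 (CMe2); tether C11–C12 to the butenolide.
Retrosynthesis: cut C12–C(butenolide), then reverse the shift (C4–C5 back to C4–C6) to a cis-decalin-4,6-diol 5-mesylate with ring A = C6, C7, C1, C2, C3, C4 and ring B = C6, C5, C8, C9, C10, C4.
Ring B is then cut at C5–C8 (aldol), C4–C10 (reverse prenylation of a C4 ketone) and C5–C6 (alkenyl addition to a C6 ketone), which leaves a 2,2,3-trisubstituted cyclohexanone.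
Forward: ring A is made first, ring B is closed on it by aldol addition, the shift then turns the two six-membered rings into the five- and seven-membered rings in one step, and the butenolide is coupled last.
Stereochemistry: C1 from a catalyst-controlled conjugate addition, C7 from methylation anti to the C1 methyl, C6 from attack anti to the C7 side chain, C4 from chelation by the C6 oxygen, decalin C5 from the chelated aldol, C9 from hydroxyl-directed hydride delivery, and C5 of the target from inversion in the stereospecific shift.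

Key step: step 14

Remark: target locants are used for all intermediates; β is the face of ring A that carries the C1 methyl group and α the opposite face. The side-chain oxygen is carried as a benzyl ether because it must survive ozone and Et2AlCl and can be removed by hydrogenolysis before the butenolide alkene is present.
Remark: benzyl 2-bromoethyl ether, Me2C=CHMgBr, Me2C=CHCH2MgCl and 4-bromofuran-2(5H)-one are taken as purchasable.

Step 1
Reactants: 1 2-methoxybenzoic acid; 2 benzyl 2-bromoethyl ether
Product: 5 2-[2-(benzyloxy)ethyl]cyclohex-2-en-1-one, via dilithium Birch dianion 3 (not isolated), via alkylated diene acid 4 (not isolated)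
Conditions: Li, NH3(l)/THF, −78 °C; isoprene (discharges excess Li); 2, −78 → −33 °C; NH4Cl; then 2 M HCl, THF, 60 °C
Reagents that add atoms: water, O
Why: Birch reduction–alkylation of the benzoic acid places the side chain on the carboxyl-bearing carbon, and acid then hydrolyses the enol ether, decarboxylates the β-keto acid and moves the alkene into conjugation (known route to 2-alkylcyclohexenones); excess lithium is destroyed before the bromide is added so that the benzyl ether is not reduced.

Step 2
Reactants: 5 2-[2-(benzyloxy)ethyl]cyclohex-2-en-1-one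
Product: 7 {[(3R)-2-[2-(benzyloxy)ethyl]-3-methylcyclohex-1-en-1-yl]oxy}trimethylsilane, via dimethylaluminium enolate 6 (not isolated)
Conditions: Me3Al, CuTC [Cu(O2C-C4H3S), copper thiophene-2-carboxylate] (2 mol %), BINOL/bis(1-phenylethyl)amine phosphoramidite (4 mol %, enantiomer that gives the 3R product), Et2O, −30 °C; then Me3SiOTf, −30 → 0 °C
Reagents that add atoms: trimethylaluminium, C[Al](C)C; trimethylsilyl trifluoromethanesulfonate, C[Si](C)(C)OS(=O)(=O)C(F)(F)F
Why: Copper-catalysed asymmetric conjugate addition of Me3Al to a 2-substituted cyclohexenone, in which the chiral phosphoramidite–copper complex selects the enone face and so sets C1, followed by O-silylation of the regiodefined aluminium enolate.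

Step 3
Reactants: 7 {[(3R)-2-[2-(benzyloxy)ethyl]-3-methylcyclohex-1-en-1-yl]oxy}trimethylsilane
Product: 9 (2R,3R)-2-[2-(benzyloxy)ethyl]-2,3-dimethylcyclohexan-1-one, via lithium enolate 8 (not isolated)
Conditions: MeLi, THF, 0 °C; then MeI, DMPU, −78 → 0 °C
Reagents that add atoms: iodomethane, CI
Why: MeLi releases the regiodefined lithium enolate, and enolate alkylation should take place on the face anti to the neighbouring C1 methyl (pseudo-axial to avoid A(1,2) strain), so the new C7 methyl is expected trans to the C1 methyl and the side chain cis to it.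

Step 4
Reactants: 9 (2R,3R)-2-[2-(benzyloxy)ethyl]-2,3-dimethylcyclohexan-1-one
Product: 10 (5R,6R)-6-[2-(benzyloxy)ethyl]-2-hydroxy-5,6-dimethylcyclohex-2-en-1-one
Conditions: KOtBu, O2 (1 atm), tBuOH/DME, 20 °C; dil. HCl quench
Reagents that add atoms: dioxygen, O=O
Why: Base-mediated autoxidation of a ketone (enolate, α-hydroperoxide, 1,2-dione isolated as its enol) can occur only at C4 because the other α-carbon, C7, is quaternary.

Step 5
Reactants: 10 (5R,6R)-6-[2-(benzyloxy)ethyl]-2-hydroxy-5,6-dimethylcyclohex-2-en-1-one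
Product: 11 (5R,6R)-6-[2-(benzyloxy)ethyl]-2-methoxy-5,6-dimethylcyclohex-2-en-1-one
Conditions: Me2SO4, K2CO3, acetone, reflux
Reagents that add atoms: dimethyl sulfate, COS(=O)(=O)OC
Why: Williamson-type O-methylation of the acidic diosphenol enol masks C4 as a methyl enol ether and leaves C6 as the only ketone.

Step 6
Reactants: 11 (5R,6R)-6-[2-(benzyloxy)ethyl]-2-methoxy-5,6-dimethylcyclohex-2-en-1-one
Product: 13 (2R,3R,4R)-3-[2-(benzyloxy)ethyl]-2-hydroxy-3,4-dimethyl-2-(2-methylprop-1-en-1-yl)cyclohexan-1-one, via tertiary carbinol enol ether 12 (not isolated)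
Conditions: Me2C=CHMgBr, CeCl3, THF, −78 → 0 °C; then 0.5 M HCl, THF, 0 °C
Reagents that add atoms: 2-methylprop-1-enylmagnesium bromide, CC(C)=C[Mg]Br; water, O
Why: Organocerium 1,2-addition to the hindered enone carbonyl should come from the α face, anti to the pseudo-axial C7 side chain in the half-chair that keeps the C1 methyl equatorial (the other half-chair puts that methyl axial over the carbonyl), which sets C6 with its hydroxyl β; brief dilute acid then hydrolyses only the enol ether to the C4 ketone.

Step 7
Reactants: 13 (2R,3R,4R)-3-[2-(benzyloxy)ethyl]-2-hydroxy-3,4-dimethyl-2-(2-methylprop-1-en-1-yl)cyclohexan-1-one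
Product: 14 ring A 4β,6β-diol carrying 4α-(2-methylbut-3-en-2-yl) and 6α-(2-methylprop-1-enyl) groups (7α-Me, 7β-CH2CH2OBn, 1β-Me)
Conditions: Me2C=CHCH2MgCl (3 equiv), THF, −78 °C; NH4Cl (aq)
Reagents that add atoms: 3-methylbut-2-enylmagnesium chloride, CC(C)=CC[Mg]Cl
Why: Chelation-controlled (Cram-chelate) γ-selective addition of an allylic Grignard reagent (reverse prenylation): the equatorial C6 magnesium alkoxide chelates the C4 carbonyl, the β (axial) approach is blocked by the axial C7 side chain, and the tertiary allyl terminus should therefore bond to C4 from the α face, giving the C4 hydroxyl cis to the C6 hydroxyl.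

Step 8
Reactants: 14 ring A 4β,6β-diol carrying 4α-(2-methylbut-3-en-2-yl) and 6α-(2-methylprop-1-enyl) groups
Product: 15 ring A 4β,6β-diol carrying 4α-(2-methyl-3-oxobutan-2-yl) and 6α-(2-methylprop-1-enyl) groups
Conditions: PdCl2 (10 mol %), CuCl, O2 (1 atm), DMF/H2O, 25 °C
Reagents that add atoms: water, O
Why: Tsuji–Wacker oxidation: Markovnikov hydroxypalladation of the only monosubstituted alkene gives the C9 methyl ketone (C8 = its methyl), while the trisubstituted 2-methylpropenyl group is too hindered to react.

Step 9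
Reactants: 15 ring A 4β,6β-diol carrying 4α-(2-methyl-3-oxobutan-2-yl) and 6α-(2-methylprop-1-enyl) groups
Product: 17 ring A 4β,6β-diol carrying 4α-(2-methyl-3-oxobutan-2-yl) and 6α-formyl groups, via secondary ozonide 16 (not isolated)
Conditions: O3, CH2Cl2, −78 °C (indicator end point); then PPh3, −78 → 20 °C
Reagents that add atoms: ozone, [O-][O+]=O
Why: Ozonolysis with reductive work-up cleaves the one remaining alkene to the C5 aldehyde; periodate-based cleavage is avoided because it could also cut the C4,C6-diol.

Step 10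
Reactants: 17 ring A 4β,6β-diol carrying 4α-(2-methyl-3-oxobutan-2-yl) and 6α-formyl groups
Product: 18 cis-fused decalin 4β,5β,6β-triol 9-ketone (7α-Me, 7β-CH2CH2OBn, 1β-Me, 10,10-Me2)
Conditions: LiN(SiMe3)2 (3.3 equiv), THF, −78 °C; AcOH, −78 °C
Reagents that add atoms: none
Why: Intramolecular aldol addition (6-enolexo): the C8 methyl is the only enolisable position and the C5 aldehyde the only non-enolisable electrophile, lithium chelation of the aldehyde by the C6 alkoxide together with a chair transition state should place the new C5 hydroxyl equatorial on ring B (β, cis to the C6 hydroxyl), and the cis ring fusion follows from the C4 and C6 centres already in place.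

Step 11
Reactants: 18 cis-fused decalin 4β,5β,6β-triol 9-ketone
Product: 19 cis-fused decalin 4β,5β,6β,9α-tetraol
Conditions: Me4NBH(OAc)3, MeCN/AcOH, −30 → 0 °C
Reagents that add atoms: none
Why: Hydroxyl-directed reduction with triacetoxyborohydride (Evans–Saksena type): hydride is delivered from the β-face hydroxyls at C4 and C5 to give the 9α (anti) alcohol, external α attack being blocked in any case by the axial C3 methylene, and the acidic medium avoids retro-aldol cleavage.

Step 12
Reactants: 19 cis-fused decalin 4β,5β,6β,9α-tetraol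
Product: 21 cis-fused decalin 4β,6β,9α-triol 5β-mesylate, via dibutylstannylene acetal 20 (not isolated)
Conditions: Bu2SnO (1.05 equiv), toluene, reflux (−H2O); then MsCl (1.1 equiv), CH2Cl2, 0 °C
Reagents that add atoms: methanesulfonyl chloride, CS(=O)(=O)Cl
Why: Regioselective sulfonylation through a stannylene acetal: the acetal can form only across cis hydroxyls that include the C5 oxygen, within it the secondary oxygen is the nucleophilic one, and the isolated axial C9 hydroxyl and both tertiary hydroxyls should stay free.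

Step 13
Reactants: 21 cis-fused decalin 4β,6β,9α-triol 5β-mesylate
Product: 22 cis-fused decalin 4β,6β-diol 5β-mesylate 9α-tert-butyldimethylsilyl ether
Conditions: tBuMe2SiOTf (1.2 equiv), 2,6-lutidine, CH2Cl2, −78 °C
Reagents that add atoms: tert-butyldimethylsilyl trifluoromethanesulfonate, CC(C)(C)[Si](C)(C)OS(=O)(=O)C(F)(F)F
Why: Silyl triflate silylation of the only remaining secondary alcohol (the two tertiary hydroxyls are flanked by quaternary carbons and should not react at −78 °C); the silyl ether removes the C9 oxygen as a donor for C8–C9 fragmentation in the next step.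

Step 14
Reactants: 22 cis-fused decalin 4β,6β-diol 5β-mesylate 9α-tert-butyldimethylsilyl ether
Product: 23 trans-fused hydroazulenone (C6 ketone, 4β-OH, 5α-H, 9α-OSiMe2tBu, 7α-Me, 7β-CH2CH2OBn, 1β-Me, 10,10-Me2)
Conditions: Et2AlCl (3 equiv), CH2Cl2, −78 → −20 °C; aq. potassium sodium tartrate
Reagents that add atoms: none
Why: Et2AlCl turns both tertiary hydroxyls into aluminium alkoxides and activates the sulfonate, and as the C5–O bond ionises the C6 oxygen donates while the C4–C6 σ-bond, anti-periplanar to the leaving group, shifts to C5 and leaves the C6 carbonyl. The closest known reaction type is the pinacol-type (semipinacol) rearrangement of 2-hydroxy sulfonates, as used to turn decalin diol monosulfonates into hydroazulenones. No ring is closed by a separate cyclisation: the cyclopentane (C4, C5, C8, C9, C10) arises by ring contraction as C4–C5 forms, and the cycloheptanone (C1–C7) by ring expansion as C4–C6 breaks, both in the same 1,2-alkyl shift. The new stereocentre C5 is controlled by the β configuration of the C5–O bond, which is displaced with inversion while C4 migrates with retention, so the C4 hydroxyl and C5 hydrogen end up trans. The step needs migration of C4 rather than C7 and no fragmentation: the reactive chair holds the mesylate equatorial on ring B because the other chair would force quaternary C7 axial against a C10 methyl, the C9 silyl ether blocks C8–C9 cleavage, and the cis relation of the C6 hydroxyl and the mesylate excludes epoxide formation.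

Step 15
Reactants: 23 trans-fused hydroazulenone benzyl ether
Product: 24 trans-fused hydroazulenone primary alcohol (7β-CH2CH2OH)
Conditions: H2 (1 atm), Pd/C (palladium on carbon), EtOAc, 25 °C
Reagents that add atoms: none
Why: Hydrogenolysis of the benzyl ether; no alkene is present, and the hindered ketone, the silyl ether and the tertiary alcohol are not affected.

Step 16
Reactants: 24 trans-fused hydroazulenone primary alcohol
Product: 25 trans-fused hydroazulenone primary iodide (7β-CH2CH2I)
Conditions: I2, PPh3, imidazole, CH2Cl2, 0 → 25 °C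
Reagents that add atoms: iodine, II
Why: Appel-type iodination converts the only primary alcohol by SN2 displacement of its oxyphosphonium salt; the hindered tertiary C4 hydroxyl cannot react.

Step 17
Reactants: 25 trans-fused hydroazulenone primary iodide; 26 4-bromofuran-2(5H)-one
Product: 28 silyl-protected target (9α-OSiMe2tBu), via alkylzinc iodide 27 (not isolated)
Conditions: Zn dust, LiCl, THF, 40 °C; then 26, Pd2(dba)3 (2.5 mol %), SPhos (10 mol %), THF/DMA, 25 °C
Reagents that add atoms: none
Why: Zinc insertion into the primary C–I bond followed by palladium-catalysed Negishi sp3–sp2 coupling with the β-bromobutenolide; the neutral conditions spare the β-hydroxy ketone and the epimerisable C5 centre.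

Step 18
Reactants: 28 silyl-protected target
Product: 29 CNP0077405.3
Conditions: HF·pyridine, THF/pyridine, 0 → 25 °C
Reagents that add atoms: none
Why: Fluoride-mediated desilylation under buffered acidic conditions frees the C9 alcohol without the base that could cause retro-aldol cleavage, C5 epimerisation or butenolide isomerisation.

Compound list
1 | 2-methoxybenzoic acid | COc1ccccc1C(O)=O | starting material
2 | benzyl 2-bromoethyl ether | BrCCOCc1ccccc1 | starting material
3 | dilithium dianion of 2-methoxy-1,4-dihydrobenzoic acid (Birch dianion) | COC1=CCC=CC1=C([O-])[O-].[Li+].[Li+] | intermediate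
4 | 1-[2-(benzyloxy)ethyl]-2-methoxycyclohexa-2,5-diene-1-carboxylic acid | COC1=CCC=CC1(CCOCc1ccccc1)C(O)=O | intermediate
5 | 2-[2-(benzyloxy)ethyl]cyclohex-2-en-1-one | O=C1CCCC=C1CCOCc1ccccc1 | intermediate
6 | dimethylaluminium enolate of (3R)-2-[2-(benzyloxy)ethyl]-3-methylcyclohexanone | C[C@@H]1CCCC(O[Al](C)C)=C1CCOCc1ccccc1 | intermediate
7 | {[(3R)-2-[2-(benzyloxy)ethyl]-3-methylcyclohex-1-en-1-yl]oxy}trimethylsilane | C[C@@H]1CCCC(O[Si](C)(C)C)=C1CCOCc1ccccc1 | intermediate
8 | lithium enolate of (3R)-2-[2-(benzyloxy)ethyl]-3-methylcyclohexanone | [Li+].C[C@@H]1CCCC([O-])=C1CCOCc1ccccc1 | intermediate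
9 | (2R,3R)-2-[2-(benzyloxy)ethyl]-2,3-dimethylcyclohexan-1-one (C6 ketone; 7α-Me, 7β-side chain, 1β-Me) | C[C@@H]1CCCC(=O)[C@]1(C)CCOCc1ccccc1 | intermediate
10 | (5R,6R)-6-[2-(benzyloxy)ethyl]-2-hydroxy-5,6-dimethylcyclohex-2-en-1-one | C[C@@H]1CC=C(O)C(=O)[C@]1(C)CCOCc1ccccc1 | intermediate
11 | (5R,6R)-6-[2-(benzyloxy)ethyl]-2-methoxy-5,6-dimethylcyclohex-2-en-1-one | C[C@@H]1CC=C(OC)C(=O)[C@]1(C)CCOCc1ccccc1 | intermediate
12 | tertiary carbinol enol ether: C6 β-OH and α-(2-methylprop-1-enyl), C4 methyl enol ether | C[C@@H]1CC=C(OC)[C@@](O)(C=C(C)C)[C@]1(C)CCOCc1ccccc1 | intermediate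
13 | (2R,3R,4R)-3-[2-(benzyloxy)ethyl]-2-hydroxy-3,4-dimethyl-2-(2-methylprop-1-en-1-yl)cyclohexan-1-one (C4 ketone, 6β-OH) | C[C@@H]1CCC(=O)[C@@](O)(C=C(C)C)[C@]1(C)CCOCc1ccccc1 | intermediate
14 | ring A diol: 4β-OH, 4α-(2-methylbut-3-en-2-yl), 6β-OH, 6α-(2-methylprop-1-enyl), 7α-Me, 7β-CH2CH2OBn, 1β-Me | C[C@@H]1CC[C@@](O)(C(C)(C)C=C)[C@@](O)(C=C(C)C)[C@]1(C)CCOCc1ccccc1 | intermediate
15 | ring A diol methyl ketone: as 14 with 4α-(2-methyl-3-oxobutan-2-yl) | C[C@@H]1CC[C@@](O)(C(C)(C)C(C)=O)[C@@](O)(C=C(C)C)[C@]1(C)CCOCc1ccccc1 | intermediate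
16 | secondary ozonide of 15 (3,3-dimethyl-1,2,4-trioxolan-5-yl at C6, mixture at the trioxolane carbon) | C[C@@H]1CC[C@@](O)(C(C)(C)C(C)=O)[C@@](O)(C2OOC(C)(C)O2)[C@]1(C)CCOCc1ccccc1 | intermediate
17 | ring A diol keto aldehyde: 4α-(2-methyl-3-oxobutan-2-yl), 6α-CHO, 4β,6β-diol | C[C@@H]1CC[C@@](O)(C(C)(C)C(C)=O)[C@@](O)(C=O)[C@]1(C)CCOCc1ccccc1 | intermediate
18 | cis-fused decalin 4β,5β,6β-triol 9-ketone (ring B: C6, C5, C8, C9, C10, C4) | C[C@@H]1CC[C@]2(O)[C@@](O)([C@@H](O)CC(=O)C2(C)C)[C@]1(C)CCOCc1ccccc1 | intermediate
19 | cis-fused decalin 4β,5β,6β,9α-tetraol | C[C@@H]1CC[C@]2(O)[C@@](O)([C@@H](O)C[C@H](O)C2(C)C)[C@]1(C)CCOCc1ccccc1 | intermediate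
20 | C5,C6-O-dibutylstannylene acetal of 19 | C[C@@H]1CC[C@]2(O)[C@]3(O[Sn](CCCC)(CCCC)O[C@H]3C[C@H](O)C2(C)C)[C@]1(C)CCOCc1ccccc1 | intermediate
21 | cis-fused decalin 4β,6β,9α-triol 5β-mesylate | C[C@@H]1CC[C@]2(O)[C@@](O)([C@@H](OS(C)(=O)=O)C[C@H](O)C2(C)C)[C@]1(C)CCOCc1ccccc1 | intermediate
22 | cis-fused decalin 4β,6β-diol 5β-mesylate 9α-tert-butyldimethylsilyl ether (key-step precursor) | C[C@@H]1CC[C@]2(O)[C@@](O)([C@@H](OS(C)(=O)=O)C[C@H](O[Si](C)(C)C(C)(C)C)C2(C)C)[C@]1(C)CCOCc1ccccc1 | intermediate
23 | trans-fused hydroazulenone: C6 ketone, 4β-OH, 5α-H, 9α-OSiMe2tBu, 7β-CH2CH2OBn (key-step product) | C[C@@H]1CC[C@]2(O)[C@H](C[C@H](O[Si](C)(C)C(C)(C)C)C2(C)C)C(=O)[C@]1(C)CCOCc1ccccc1 | intermediate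
24 | trans-fused hydroazulenone primary alcohol (7β-CH2CH2OH) | C[C@@H]1CC[C@]2(O)[C@H](C[C@H](O[Si](C)(C)C(C)(C)C)C2(C)C)C(=O)[C@]1(C)CCO | intermediate
25 | trans-fused hydroazulenone primary iodide (7β-CH2CH2I) | C[C@@H]1CC[C@]2(O)[C@H](C[C@H](O[Si](C)(C)C(C)(C)C)C2(C)C)C(=O)[C@]1(C)CCI | intermediate
26 | 4-bromofuran-2(5H)-one | BrC1=CC(=O)OC1 | starting material
27 | alkylzinc iodide from 25 (7β-CH2CH2ZnI) | C[C@@H]1CC[C@]2(O)[C@H](C[C@H](O[Si](C)(C)C(C)(C)C)C2(C)C)C(=O)[C@]1(C)CC[Zn]I | intermediate
28 | 9-O-tert-butyldimethylsilyl ether of the target | C[C@@H]1CC[C@]2(O)[C@H](C[C@H](O[Si](C)(C)C(C)(C)C)C2(C)C)C(=O)[C@]1(C)CCC1=CC(=O)OC1 | intermediate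
29 | CNP0077405.3: 4-[2-(hydroazulenon-7-yl)ethyl]furan-2(5H)-one with 4β-OH, 5α-H, 9α-OH, 7α-Me, 1β-Me, 10,10-Me2 | C[C@@H]1CC[C@]2(O)[C@H](C[C@H](O)C2(C)C)C(=O)[C@]1(C)CCC1=CC(=O)OC1 | target

Total step count: 18. Longest linear sequence: 18 steps (from 1 to 29; 26 enters at step 17).

Steps most likely to fail

Step 7. The tertiary end of the allyl reagent may not reach the crowded C4 carbonyl, may bond through its primary end instead, or may add without chelation control and give the wrong C4 epimer. The fallback sets out from 13 and makes the C4–C10 bond by a Reformatsky reaction: ethyl 2-bromo-2-methylpropanoate and activated Zn in THF should give the β-hydroxy ester F1, again under chelation by the C6 zinc alkoxide. Excess Me3SiCH2Li followed by methanol should then convert the ester, through the α-trimethylsilyl ketone F2, into the methyl ketone. The route is rejoined at 15, and step 8 is then not needed.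

Step 12. Site selectivity between the two secondary hydroxyls may be lost, with sulfonylation at the C9 oxygen or at both. The fallback sets out from 19 and separates the two positions by protection: 2-methoxypropene with pyridinium p-toluenesulfonate should tie the cis C5/C6 diol into the acetonide F3, tBuMe2SiOTf and 2,6-lutidine then silylate the only free secondary hydroxyl to give the silyl ether acetonide F4, and aqueous acetic acid in THF removes the acetal to give the C9 silyl ether triol F5. In F5 the C5 hydroxyl is the only secondary alcohol, so MsCl and Et3N should give the mesylate directly. The route is rejoined at 22.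

Step 17. The alkylzinc reagent may be protonated by the free tertiary hydroxyl before it couples, or zinc insertion and transmetalation may be slow beside the β-hydroxy ketone. The fallback sets out from 25 and 26 and avoids any preformed organometallic: a nickel-catalysed reductive cross-electrophile coupling (NiBr2(dme), 4,4'-di-tert-butyl-2,2'-bipyridine, Mn powder, NaI, DMA) joins the alkyl iodide and the bromobutenolide directly and tolerates free alcohols. The route is rejoined at 28; this fallback makes no new compound (F0).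

Further compounds
F1 | step 7 | β-hydroxy ester: ring A 4β,6β-diol with 4α-(1-ethoxy-2-methyl-1-oxopropan-2-yl) and 6α-(2-methylprop-1-enyl) | C[C@@H]1CC[C@@](O)(C(C)(C)C(=O)OCC)[C@@](O)(C=C(C)C)[C@]1(C)CCOCc1ccccc1
F2 | step 7 | α-trimethylsilyl ketone: as F1 with the ester replaced by C(=O)CH2SiMe3 | C[C@@H]1CC[C@@](O)(C(C)(C)C(=O)C[Si](C)(C)C)[C@@](O)(C=C(C)C)[C@]1(C)CCOCc1ccccc1
F3 | step 12 | C5,C6-O-isopropylidene acetal of tetraol 19 | C[C@@H]1CC[C@]2(O)[C@]3(OC(C)(C)O[C@H]3C[C@H](O)C2(C)C)[C@]1(C)CCOCc1ccccc1
F4 | step 12 | 9α-tert-butyldimethylsilyl ether of acetonide F3 | C[C@@H]1CC[C@]2(O)[C@]3(OC(C)(C)O[C@H]3C[C@H](O[Si](C)(C)C(C)(C)C)C2(C)C)[C@]1(C)CCOCc1ccccc1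
F5 | step 12 | cis-fused decalin 4β,5β,6β-triol 9α-tert-butyldimethylsilyl ether | C[C@@H]1CC[C@]2(O)[C@@](O)([C@@H](O)C[C@H](O[Si](C)(C)C(C)(C)C)C2(C)C)[C@]1(C)CCOCc1ccccc1
F0 | step 17 | none | none
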